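**Assumption:** CNP0158207.1 is taken to be exactly the given SMILES. Ring positions are numbered as in carvone (C1 = carbon that ends as the ring angelate carbinol, C2 = methyl-bearing carbon, C3 = CHCl, C5 = side-chain carbon, C6 = free secondary carbinol); side-chain carbons are primed from the =CH2 carbon (C1′).

## Retrosynthetic overview

1. The side-chain oxirane is made last by catalyst-controlled Shi epoxidation of a prenyl alkene; it is the only ring that is built and kept.
2. Both angelates come from one double Yamaguchi-type esterification; the side-chain carbinol comes from a 2-substituted acrolein plus allyl (Brown), then cross-metathesis to prenyl; the acrolein comes from allylic oxidation of the isopropenyl group.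
3. Key C–O disconnection: the ring chlorohydrin (C2–O, C3–Cl) comes from a hydroxyl-directed one-flask chlorohydroxylation of an all-cis cyclohexenol (a ring oxirane forms and is opened in the same flask).
4. The all-cis C1/C6 oxygens come from Rubottom oxidation of (S)-carvone (C6–O), then enolate kinetic protonation and Luche reduction, both from the face anti to the isopropenyl group.
5. The carbocycle and C5 come unchanged from (S)-(+)-carvone. Ring order: cyclohexene (bought), transient 2,3-oxirane (step 3), side-chain oxirane (step 9).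

## Route

Step 1
Reactants: 1 (S)-(+)-carvone; 2 chlorotriethylsilane; 3 3-chloroperoxybenzoic acid
Product: 7 (5R,6R)-2-methyl-5-(prop-1-en-2-yl)-6-(triethylsilyloxy)cyclohex-2-en-1-one, via lithium dienolate 4 (not isolated), via triethylsilyl dienol ether 5 (not isolated), via silyloxy epoxide 6 (not isolated)
Conditions: LiN(iPr)2, THF, −78 °C; Et3SiCl, −78 → 0 °C; then mCPBA, hexane/CH2Cl2, −20 → 0 °C
Reagents that add atoms: chlorotriethylsilane, CC[Si](CC)(CC)Cl; 3-chloroperoxybenzoic acid, O=C(OO)c1cccc(Cl)c1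
Why: Kinetic C6 deprotonation and O-silylation give the cross-conjugated dienol ether, whose electron-rich enol double bond is epoxidised in preference to the other alkenes and opens with 1,4-silyl shift (Rubottom oxidation) to the α′-silyloxy enone; the C6 configuration (expected mainly trans, oxidant anti to the isopropenyl group) does not matter because step 2 resets it.

Step 2
Reactants: 7 (5R,6R)-2-methyl-5-(prop-1-en-2-yl)-6-(triethylsilyloxy)cyclohex-2-en-1-one
Product: 10 (1R,5R,6S)-2-methyl-5-(prop-1-en-2-yl)-6-(triethylsilyloxy)cyclohex-2-en-1-ol, via lithium enolate 8 (not isolated), via cis silyloxy ketone 9 (not isolated)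
Conditions: LiN(iPr)2, THF, −78 °C; AcOH/THF, −90 °C; then CeCl3·7H2O, MeOH, NaBH4, −78 °C (same flask)
Reagents that add atoms: none
Why: In the tetrasubstituted enolate, allylic 1,2-strain puts the isopropenyl group pseudoaxial, so kinetic C-protonation (contra-thermodynamic epimerisation) and then Luche 1,2-reduction both occur from the face anti to it, setting C6 (silyloxy cis to the side chain) and C1 (hydroxyl cis to both), and reducing in the same flask prevents the cis ketone from epimerising back.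

Step 3
Reactants: 10 (1R,5R,6S)-2-methyl-5-(prop-1-en-2-yl)-6-(triethylsilyloxy)cyclohex-2-en-1-ol; 11 tert-butyl hydroperoxide; 12 dichlorodiisopropoxytitanium
Product: 14 (1S,2S,3S,5R,6S)-3-chloro-2-methyl-5-(prop-1-en-2-yl)-6-(triethylsilyloxy)cyclohexane-1,2-diol, via epoxy alcohol 13 (not isolated)
Conditions: TiCl2(OiPr)2 (1.2 equiv), t-BuOOH (2 equiv, decane), 4 Å molecular sieves, CH2Cl2, −20 → 0 °C; aq. tartaric acid work-up
Reagents that add atoms: tert-butyl hydroperoxide, CC(C)(C)OO; dichlorodiisopropoxytitanium, CC(C)O[Ti](Cl)(Cl)OC(C)C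
Why: Proposed new method: one chlorotitanium peroxide reagent does hydroxyl-directed epoxidation and chloride delivery in a single flask — the C1 alkoxide binds titanium, the bound tert-butyl peroxide transfers oxygen to the alkene face syn to C1–O (Sharpless/Henbest-type directed epoxidation), and the still-chelated, Lewis-acid-activated epoxy alkoxide 13 is opened by titanium-bound chloride at the distal secondary C3 from the opposite face (trans-diaxial Fürst–Plattner opening in the half-chair with the C5 group equatorial), giving the tertiary C2–OH cis to C1–OH and the anti C3–Cl while the undirected isopropenyl alkene is untouched; the closest known reactions are titanium/TBHP epoxidation of allylic alcohols, the chlorodiol formation seen with TiCl2(OiPr)2–tartrate on primary acyclic allylic alcohols, and titanium-assisted C3 halide opening of isolated 2,3-epoxy alcohols, none shown as a substrate-directed one-flask process on a cyclic trisubstituted secondary allylic alcohol.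

Step 4
Reactants: 14 (1S,2S,3S,5R,6S)-3-chloro-2-methyl-5-(prop-1-en-2-yl)-6-(triethylsilyloxy)cyclohexane-1,2-diol; 11 tert-butyl hydroperoxide
Product: 16 (1S,2S,3S,5R,6S)-3-chloro-2-methyl-5-(3-oxoprop-1-en-2-yl)-6-(triethylsilyloxy)cyclohexane-1,2-diol, via allylic alcohol 15 (not isolated)
Conditions: SeO2 (30 mol%), t-BuOOH, salicylic acid (10 mol%), CH2Cl2, rt; filter; MnO2, CH2Cl2, rt
Reagents that add atoms: tert-butyl hydroperoxide, CC(C)(C)OO
Why: With the ring alkene consumed, the isopropenyl group is the only olefin, so the SeO2 ene/[2,3]-sigmatropic allylic oxidation (oxygen relayed from TBHP) attacks its methyl group in preference to the ring CH and MnO2 then oxidises only the primary allylic alcohol, creating no stereocentre.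

Step 5
Reactants: 16 (1S,2S,3S,5R,6S)-3-chloro-2-methyl-5-(3-oxoprop-1-en-2-yl)-6-(triethylsilyloxy)cyclohexane-1,2-diol; 17 (−)-B-allyldiisopinocampheylborane (the reagent derived from (+)-α-pinene)
Product: 19 (1S,2S,3S,5R,6S)-3-chloro-5-[(3S)-3-hydroxyhexa-1,5-dien-2-yl]-2-methyl-6-(triethylsilyloxy)cyclohexane-1,2-diol, via borinate ester 18 (not isolated)
Conditions: (−)-Ipc2B(allyl) (2.5 equiv), Et2O, −78 °C; then HOCH2CH2NH2, rt
Reagents that add atoms: (−)-B-allyldiisopinocampheylborane, C=CCB([C@@H]1C[C@@H]2C[C@H]([C@H]1C)C2(C)C)[C@@H]1C[C@@H]2C[C@H]([C@H]1C)C2(C)C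
Why: Brown allylboration through a chair Zimmerman–Traxler transition state is reagent-controlled, the (+)-α-pinene-derived borane giving the (3′S)-carbinol (same facial sense as (S)-1-phenylbut-3-en-1-ol from benzaldehyde), and at −78 °C the aldehyde reacts far faster than the free hydroxyls, which only consume excess reagent.

Step 6
Reactants: 19 (1S,2S,3S,5R,6S)-3-chloro-5-[(3S)-3-hydroxyhexa-1,5-dien-2-yl]-2-methyl-6-(triethylsilyloxy)cyclohexane-1,2-diol; 20 angelic acid
Product: 21 (1S,2S,3S,5R,6S)-3-chloro-2-hydroxy-2-methyl-5-{(3S)-3-[(Z)-2-methylbut-2-enoyloxy]hexa-1,5-dien-2-yl}-6-(triethylsilyloxy)cyclohexyl (Z)-2-methylbut-2-enoate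
Conditions: angelic acid, 2,4,6-Cl3C6H2COCl, Et3N, toluene, rt (mixed anhydride); then 19, toluene, 80 °C
Reagents that add atoms: angelic acid, C/C=C(/C)C(=O)O
Why: Yamaguchi-type acylation with the mixed angelic 2,4,6-trichlorobenzoic anhydride and no DMAP esterifies the two secondary hydroxyls (C1 and C3′) with retention and without Z→E isomerisation of the angelate, while the tertiary C2–OH is too hindered to react and C6 is blocked as its silyl ether.

Step 7
Reactants: 21 (1S,2S,3S,5R,6S)-3-chloro-2-hydroxy-2-methyl-5-{(3S)-3-[(Z)-2-methylbut-2-enoyloxy]hexa-1,5-dien-2-yl}-6-(triethylsilyloxy)cyclohexyl (Z)-2-methylbut-2-enoate; 22 2-methylbut-2-ene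
Product: 23 (1S,2S,3S,5R,6S)-3-chloro-2-hydroxy-2-methyl-5-{(3S)-6-methyl-3-[(Z)-2-methylbut-2-enoyloxy]hepta-1,5-dien-2-yl}-6-(triethylsilyloxy)cyclohexyl (Z)-2-methylbut-2-enoate
Conditions: RuCl2(=CHPh)(PCy3)(H2IMes) (second-generation Grubbs catalyst, 5 mol%), 2-methylbut-2-ene/CH2Cl2, 40 °C
Reagents that add atoms: 2-methylbut-2-ene, CC=C(C)C
Why: Olefin cross-metathesis occurs only at the monosubstituted terminal alkene (the 1,1-disubstituted alkene next to the acyloxy carbon and the electron-poor trisubstituted angelate alkenes are inert), exchanging =CH2 for =CMe2 with loss of propene and touching no stereocentre.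

Step 8
Reactants: 23 (1S,2S,3S,5R,6S)-3-chloro-2-hydroxy-2-methyl-5-{(3S)-6-methyl-3-[(Z)-2-methylbut-2-enoyloxy]hepta-1,5-dien-2-yl}-6-(triethylsilyloxy)cyclohexyl (Z)-2-methylbut-2-enoate
Product: 24 (1S,2S,3S,5R,6S)-3-chloro-2,6-dihydroxy-2-methyl-5-{(3S)-6-methyl-3-[(Z)-2-methylbut-2-enoyloxy]hepta-1,5-dien-2-yl}cyclohexyl (Z)-2-methylbut-2-enoate
Conditions: HF·pyridine, pyridine, THF, 0 °C → rt
Reagents that add atoms: none
Why: Buffered fluoride desilylation cleaves only the Si–O bond; it is run before the acid-labile oxirane exists and under non-basic conditions, so the chlorohydrin does not close to an epoxide and the C1 angelate does not migrate to the freed cis C6 hydroxyl.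

Step 9
Reactants: 24 (1S,2S,3S,5R,6S)-3-chloro-2,6-dihydroxy-2-methyl-5-{(3S)-6-methyl-3-[(Z)-2-methylbut-2-enoyloxy]hepta-1,5-dien-2-yl}cyclohexyl (Z)-2-methylbut-2-enoate; 25 potassium peroxymonosulfate
Product: 26 (1S,2S,3S,5R,6S)-3-chloro-5-{(3S)-4-[(2R)-3,3-dimethyloxiran-2-yl]-3-[(Z)-2-methylbut-2-enoyloxy]but-1-en-2-yl}-2,6-dihydroxy-2-methylcyclohexyl (Z)-2-methylbut-2-enoate (CNP0158207.1)
Conditions: 1,2:4,5-di-O-isopropylidene-β-D-erythro-2,3-hexodiulo-2,6-pyranose (D-fructose-derived Shi ketone, 0.5–1 equiv), Oxone (2KHSO5·KHSO4·K2SO4), NaHCO3, Bu4NHSO4, MeCN–(MeO)2CH2/aq. Na2EDTA, pH ≈ 8, 0 °C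
Reagents that add atoms: potassium peroxymonosulfate, [K+].[O-]S(=O)(=O)OO
Why: Shi asymmetric epoxidation: the D-fructose-derived dioxirane epoxidises the electron-rich trisubstituted prenyl alkene through the spiro transition state that gives the (R)-oxirane carbon (catalyst control, same face as for (R,R)-epoxides from trans-alkenes), while the 1,1-disubstituted and angelate alkenes are much less reactive and pH 8 keeps the chlorohydrin and esters intact.

## Compound list

1 | (S)-(+)-carvone, (5S)-2-methyl-5-(prop-1-en-2-yl)cyclohex-2-en-1-one | C=C(C)[C@H]1CC=C(C)C(=O)C1 | starting material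
2 | chlorotriethylsilane | CC[Si](CC)(CC)Cl | starting material
3 | 3-chloroperoxybenzoic acid (mCPBA) | O=C(OO)c1cccc(Cl)c1 | starting material
4 | lithium dienolate of 1 (C1–O−, C1=C6 and C2=C3 double bonds, C5 unchanged) | C=C(C)[C@H]1CC=C(C)C([O-])=C1.[Li+] | intermediate
5 | triethylsilyl dienol ether of 1, triethyl{[(3S)-6-methyl-3-(prop-1-en-2-yl)cyclohexa-1,5-dien-1-yl]oxy}silane | C=C(C)[C@H]1CC=C(C)C(O[Si](CC)(CC)CC)=C1 | intermediate
6 | 1,6-epoxide of 5, oxirane oxygen on the face anti to the isopropenyl group, C1 bearing OSiEt3 | C=C(C)[C@H]1CC=C(C)[C@]2(O[Si](CC)(CC)CC)O[C@H]12 | intermediate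
7 | (5R,6R)-2-methyl-5-(prop-1-en-2-yl)-6-(triethylsilyloxy)cyclohex-2-en-1-one (trans, main epimer) | C=C(C)[C@H]1CC=C(C)C(=O)[C@@H]1O[Si](CC)(CC)CC | intermediate
8 | lithium (5R)-enolate of 7 (C1–O−, C1=C6 double bond, OSiEt3 on C6) | C=C(C)[C@H]1CC=C(C)C([O-])=C1O[Si](CC)(CC)CC.[Li+] | intermediate
9 | (5R,6S)-2-methyl-5-(prop-1-en-2-yl)-6-(triethylsilyloxy)cyclohex-2-en-1-one (cis) | C=C(C)[C@H]1CC=C(C)C(=O)[C@H]1O[Si](CC)(CC)CC | intermediate
10 | (1R,5R,6S)-2-methyl-5-(prop-1-en-2-yl)-6-(triethylsilyloxy)cyclohex-2-en-1-ol (OH, OSiEt3 and isopropenyl all cis) | C=C(C)[C@H]1CC=C(C)[C@@H](O)[C@H]1O[Si](CC)(CC)CC | intermediate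
11 | tert-butyl hydroperoxide | CC(C)(C)OO | starting material
12 | dichlorodiisopropoxytitanium, TiCl2(OiPr)2 | CC(C)O[Ti](Cl)(Cl)OC(C)C | starting material
13 | (1S,2S,3R,5R,6S)-2,3-epoxy-2-methyl-5-(prop-1-en-2-yl)-6-(triethylsilyloxy)cyclohexan-1-ol (oxirane cis to the C1 hydroxyl) | C=C(C)[C@H]1C[C@H]2O[C@@]2(C)[C@@H](O)[C@H]1O[Si](CC)(CC)CC | intermediate
14 | (1S,2S,3S,5R,6S)-3-chloro-2-methyl-5-(prop-1-en-2-yl)-6-(triethylsilyloxy)cyclohexane-1,2-diol | C=C(C)[C@H]1C[C@H](Cl)[C@@](C)(O)[C@@H](O)[C@H]1O[Si](CC)(CC)CC | intermediate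
15 | (1S,2S,3S,5R,6S)-3-chloro-5-(3-hydroxyprop-1-en-2-yl)-2-methyl-6-(triethylsilyloxy)cyclohexane-1,2-diol | OCC(=C)[C@H]1C[C@H](Cl)[C@@](C)(O)[C@@H](O)[C@H]1O[Si](CC)(CC)CC | intermediate
16 | (1S,2S,3S,5R,6S)-3-chloro-2-methyl-5-(3-oxoprop-1-en-2-yl)-6-(triethylsilyloxy)cyclohexane-1,2-diol | O=CC(=C)[C@H]1C[C@H](Cl)[C@@](C)(O)[C@@H](O)[C@H]1O[Si](CC)(CC)CC | intermediate
17 | (−)-B-allyldiisopinocampheylborane (from (+)-α-pinene) | C=CCB([C@@H]1C[C@@H]2C[C@H]([C@H]1C)C2(C)C)[C@@H]1C[C@@H]2C[C@H]([C@H]1C)C2(C)C | starting material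
18 | O-(diisopinocampheylboryl) ester of 19 at the new (3′S)-carbinol | C=C([C@H](CC=C)OB([C@@H]2C[C@@H]3C[C@H]([C@H]2C)C3(C)C)[C@@H]2C[C@@H]3C[C@H]([C@H]2C)C3(C)C)[C@H]1C[C@H](Cl)[C@@](C)(O)[C@@H](O)[C@H]1O[Si](CC)(CC)CC | intermediate
19 | (1S,2S,3S,5R,6S)-3-chloro-5-[(3S)-3-hydroxyhexa-1,5-dien-2-yl]-2-methyl-6-(triethylsilyloxy)cyclohexane-1,2-diol | C=C([C@H](CC=C)O)[C@H]1C[C@H](Cl)[C@@](C)(O)[C@@H](O)[C@H]1O[Si](CC)(CC)CC | intermediate
20 | angelic acid, (Z)-2-methylbut-2-enoic acid | C/C=C(/C)C(=O)O | starting material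
21 | (1S,2S,3S,5R,6S)-3-chloro-2-hydroxy-2-methyl-5-{(3S)-3-[(Z)-2-methylbut-2-enoyloxy]hexa-1,5-dien-2-yl}-6-(triethylsilyloxy)cyclohexyl (Z)-2-methylbut-2-enoate | C=C([C@H](CC=C)OC(=O)/C(C)=C\C)[C@H]1C[C@H](Cl)[C@@](C)(O)[C@@H](OC(=O)/C(C)=C\C)[C@H]1O[Si](CC)(CC)CC | intermediate
22 | 2-methylbut-2-ene | CC=C(C)C | starting material
23 | (1S,2S,3S,5R,6S)-3-chloro-2-hydroxy-2-methyl-5-{(3S)-6-methyl-3-[(Z)-2-methylbut-2-enoyloxy]hepta-1,5-dien-2-yl}-6-(triethylsilyloxy)cyclohexyl (Z)-2-methylbut-2-enoate | C=C([C@H](CC=C(C)C)OC(=O)/C(C)=C\C)[C@H]1C[C@H](Cl)[C@@](C)(O)[C@@H](OC(=O)/C(C)=C\C)[C@H]1O[Si](CC)(CC)CC | intermediate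
24 | (1S,2S,3S,5R,6S)-3-chloro-2,6-dihydroxy-2-methyl-5-{(3S)-6-methyl-3-[(Z)-2-methylbut-2-enoyloxy]hepta-1,5-dien-2-yl}cyclohexyl (Z)-2-methylbut-2-enoate | C=C([C@H](CC=C(C)C)OC(=O)/C(C)=C\C)[C@H]1C[C@H](Cl)[C@@](C)(O)[C@@H](OC(=O)/C(C)=C\C)[C@H]1O | intermediate
25 | potassium peroxymonosulfate, KHSO5 (active salt of Oxone) | [K+].[O-]S(=O)(=O)OO | starting material
26 | CNP0158207.1, (1S,2S,3S,5R,6S)-3-chloro-5-{(3S)-4-[(2R)-3,3-dimethyloxiran-2-yl]-3-[(Z)-2-methylbut-2-enoyloxy]but-1-en-2-yl}-2,6-dihydroxy-2-methylcyclohexyl (Z)-2-methylbut-2-enoate | C=C([C@H](C[C@H]1OC1(C)C)OC(=O)/C(C)=C\C)[C@H]1C[C@H](Cl)[C@@](C)(O)[C@@H](OC(=O)/C(C)=C\C)[C@H]1O | target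

## Step count and risks

Total step count: 9. Longest linear sequence: 9 steps from (S)-(+)-carvone; all other inputs are bought reagents.

Steps most likely to fail:

**Step 3** (the proposed new chlorohydroxylation). The risks are semipinacol rearrangement of the Lewis-acid-activated epoxy alcohol and chloride attack at the tertiary C2. The fallback uses known chemistry, sets out from 10 and returns at 14. VO(acac)2-catalysed, hydroxyl-directed epoxidation with t-BuOOH (CH2Cl2, 0 °C) gives epoxy alcohol 13, which is now isolated. A separate titanium-assisted, C3-selective opening with Ti(OiPr)4 and diethylammonium chloride (CH2Cl2, rt) then gives 14. This stepwise route makes no compound outside the list (F0).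

**Step 2** (kinetic protonation). The risks are incomplete facial control in the protonation and silyl scrambling in the enolate. The fallback replaces proton delivery by an SN2 inversion at C6; it sets out from 7 and returns at 10 by way of 9. HF·pyridine removes the silyl group to give trans-6-hydroxycarvone F1. A Mitsunobu reaction with chloroacetic acid (PPh3, DIAD, toluene, 0 °C → rt) gives the inverted cis-6-(chloroacetoxy)carvone F2. Thiourea/NaHCO3 in EtOH removes the chloroacetyl group to give cis-6-hydroxycarvone F3. Et3SiCl/imidazole then gives 9, which is reduced at once under the Luche conditions of step 2 to 10.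

**Step 4** (SeO2 allylic oxidation). The risks are low conversion and over-oxidation. The fallback sets out from 14 and returns at 16. Ene-type allylic chlorination of the isopropenyl group with NaOCl/CeCl3·7H2O (CH2Cl2/H2O, 0 °C) gives the allylic chloride (1S,2S,3S,5R,6S)-3-chloro-5-(3-chloroprop-1-en-2-yl)-2-methyl-6-(triethylsilyloxy)cyclohexane-1,2-diol F4. Ganem oxidation with N-methylmorpholine N-oxide (NaI cat., MeCN, rt) then converts the CH2Cl group into the aldehyde of 16.

Further compounds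
F1 | step 2 | trans-6-hydroxycarvone, (5R,6R)-6-hydroxy-2-methyl-5-(prop-1-en-2-yl)cyclohex-2-en-1-one | C=C(C)[C@H]1CC=C(C)C(=O)[C@@H]1O
F2 | step 2 | cis-6-(chloroacetoxy)carvone, (5R,6S)-2-methyl-1-oxo-5-(prop-1-en-2-yl)cyclohex-2-en-6-yl chloroacetate | C=C(C)[C@H]1CC=C(C)C(=O)[C@H]1OC(=O)CCl
F3 | step 2 | cis-6-hydroxycarvone, (5R,6S)-6-hydroxy-2-methyl-5-(prop-1-en-2-yl)cyclohex-2-en-1-one | C=C(C)[C@H]1CC=C(C)C(=O)[C@H]1O
F0 | step 3 | none | none
F4 | step 4 | (1S,2S,3S,5R,6S)-3-chloro-5-(3-chloroprop-1-en-2-yl)-2-methyl-6-(triethylsilyloxy)cyclohexane-1,2-diol | ClCC(=C)[C@H]1C[C@H](Cl)[C@@](C)(O)[C@@H](O)[C@H]1O[Si](CC)(CC)CC
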